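**Plan**

1. Numbering (daucane, used in all Why lines): C1 quaternary C–Me, C2 CHOH, C3 CH2, C4 C(OH)i-Pr, C5 ring-fusion CH, C6 CH–O-aroyl, C7 CH2, C8=C9 ring olefin, C10 CH2. Names in the compound list use their own IUPAC numbers.
2. Retrosynthesis: free the phenol, take the C2 carbinol back to the ketone, remove the 6-O-aroyl group; then cut C3–C4 and C1–C5 together, which opens both rings to one chain C3–C2–C1–C10–C9=C8–C7–C6–C5=C4.
3. Enabling feature: the cyclopentane is 1,3-dioxygenated. O–C2 sits on the middle carbon of the C1–C2–C3 unit (a 2-oxyallyl cation) and O–C4 on the C4=C5 unit (an enol ether). C1 and C5 are also linked by the arc C10–C9=C8–C7–C6 of the cycloheptene, so a tethered (3+2) closes the seven-membered ring with its first bond and the five-membered ring with its second.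
4. Chain assembly (forward): dithiane acyl anion + (R)-epichlorohydrin gives the epoxide; propiolate opening; Me2CuLi syn-addition (Z-C8=C9); allylic bromide + methoxy-lactate enolate (C1, with OMe as latent leaving group); ester to methyl ketone; dithiane off; bis(silyl enol ether).
5. Stereochemistry: C6 from (R)-epichlorohydrin; C5, C1 and C4 in the cycloaddition (A1,3 strain at C6, chair-like cycloheptene transition state, suprafacial addition to the Z enol ether); C2 by C4–OH-directed hydride delivery.

Key step: step 12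

**Route**

Step 1
Reactants: 1 2-methylpropanal; 2 propane-1,3-dithiol
Product: 3 2-(propan-2-yl)-1,3-dithiane
Conditions: BF3·OEt2 (cat.), CH2Cl2, 0 °C → rt
Reagents that add atoms: none
Why: Lewis-acid-catalysed dithioacetalisation of an aldehyde, which turns the future C4 carbonyl carbon into an acyl-anion equivalent; no stereocentre is formed.

Step 2
Reactants: 3 2-(propan-2-yl)-1,3-dithiane; 4 (R)-epichlorohydrin
Product: 7 2-{[(2R)-oxiran-2-yl]methyl}-2-(propan-2-yl)-1,3-dithiane, via lithiated dithiane 5 (not isolated), via lithium chloroalkoxide 6 (not isolated)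
Conditions: n-BuLi, THF, −20 °C; then 4, −78 °C → rt
Reagents that add atoms: none
Why: Corey–Seebach umpolung, in which the lithiated dithiane opens the epoxide of 4 at its CH2 end (faster than displacement of chloride, which would give the other enantiomer) and the chloro-alkoxide recloses by intramolecular Williamson displacement, so the C–O stereocentre (future C6) is carried over untouched from the chiral pool.

Step 3
Reactants: 7 2-{[(2R)-oxiran-2-yl]methyl}-2-(propan-2-yl)-1,3-dithiane; 8 ethyl propiolate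
Product: 10 ethyl (5S)-5-hydroxy-6-[2-(propan-2-yl)-1,3-dithian-2-yl]hex-2-ynoate, via lithium ethyl propiolate 9 (not isolated)
Conditions: 8, n-BuLi, THF, −78 °C; BF3·OEt2; then 7, −78 °C
Reagents that add atoms: none
Why: BF3-assisted opening of a terminal epoxide by a lithium acetylide (Yamaguchi–Hirao alkynylation) at the unhindered CH2 (future C7); the carbinol centre is not involved.

Step 4
Reactants: 10 ethyl (5S)-5-hydroxy-6-[2-(propan-2-yl)-1,3-dithian-2-yl]hex-2-ynoate
Product: 11 ethyl (5S)-5-{[tert-butyl(dimethyl)silyl]oxy}-6-[2-(propan-2-yl)-1,3-dithian-2-yl]hex-2-ynoate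
Conditions: TBSOTf, 2,6-lutidine, CH2Cl2, −78 → 0 °C
Reagents that add atoms: tert-butyldimethylsilyl trifluoromethanesulfonate, CC(C)(C)[Si](C)(C)OS(=O)(=O)C(F)(F)F
Why: silylation of a secondary alcohol with a silyl triflate; the ether prevents lactonisation after step 5 and ether formation after step 7, and is the C6 substituent that steers step 12.

Step 5
Reactants: 11 ethyl (5S)-5-{[tert-butyl(dimethyl)silyl]oxy}-6-[2-(propan-2-yl)-1,3-dithian-2-yl]hex-2-ynoate
Product: 12 ethyl (2Z,5S)-5-{[tert-butyl(dimethyl)silyl]oxy}-3-methyl-6-[2-(propan-2-yl)-1,3-dithian-2-yl]hex-2-enoate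
Conditions: Me2CuLi (from MeLi, CuI), THF, −78 °C; MeOH quench at −78 °C
Reagents that add atoms: lithium dimethylcuprate, [Li+].C[Cu-]C
Why: conjugate addition of a Gilman cuprate to a 2-ynoate is a syn carbocupration, and cold protonation with retention leaves the new methyl cis to H, so C7 is cis to the ester carbon (future C10) as the ring olefin C8=C9 requires.

Step 6
Reactants: 12 ethyl (2Z,5S)-5-{[tert-butyl(dimethyl)silyl]oxy}-3-methyl-6-[2-(propan-2-yl)-1,3-dithian-2-yl]hex-2-enoate
Product: 13 (2Z,5S)-5-{[tert-butyl(dimethyl)silyl]oxy}-3-methyl-6-[2-(propan-2-yl)-1,3-dithian-2-yl]hex-2-en-1-ol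
Conditions: DIBAL-H, CH2Cl2, −78 °C; Rochelle salt work-up
Reagents that add atoms: none
Why: DIBAL 1,2-reduction of an enoate to the allylic alcohol, which does not touch the olefin geometry, the dithiane or the silyl ether.

Step 7
Reactants: 13 (2Z,5S)-5-{[tert-butyl(dimethyl)silyl]oxy}-3-methyl-6-[2-(propan-2-yl)-1,3-dithian-2-yl]hex-2-en-1-ol
Product: 14 2-[(2S,4Z)-6-bromo-2-{[tert-butyl(dimethyl)silyl]oxy}-4-methylhex-4-en-1-yl]-2-(propan-2-yl)-1,3-dithiane
Conditions: CBr4, PPh3, CH2Cl2, 0 °C
Reagents that add atoms: carbon tetrabromide, BrC(Br)(Br)Br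
Why: Appel bromination of a primary allylic alcohol under neutral conditions; the bromide should be used crude to avoid allylic isomerisation.

Step 8
Reactants: 14 2-[(2S,4Z)-6-bromo-2-{[tert-butyl(dimethyl)silyl]oxy}-4-methylhex-4-en-1-yl]-2-(propan-2-yl)-1,3-dithiane; 15 methyl 2-methoxypropanoate (racemic)
Product: 17 methyl (4Z,7S)-7-{[tert-butyl(dimethyl)silyl]oxy}-2-methoxy-2,5-dimethyl-8-[2-(propan-2-yl)-1,3-dithian-2-yl]oct-4-enoate (both C2 epimers), via lithium enolate 16 (not isolated)
Conditions: 15, LDA, THF, −78 °C; then 14, −78 → −20 °C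
Reagents that add atoms: none
Why: SN2 alkylation of an α-alkoxy ester enolate by a primary allylic bromide builds the fully substituted C1 with its methyl and its methoxy leaving group; its configuration is irrelevant because it is planarised in step 12.

Step 9
Reactants: 17 methyl (4Z,7S)-7-{[tert-butyl(dimethyl)silyl]oxy}-2-methoxy-2,5-dimethyl-8-[2-(propan-2-yl)-1,3-dithian-2-yl]oct-4-enoate
Product: 19 (5Z,8S)-8-{[tert-butyl(dimethyl)silyl]oxy}-3-methoxy-3,6-dimethyl-9-[2-(propan-2-yl)-1,3-dithian-2-yl]non-5-en-2-one (both C3 epimers), via silyl ketone enolate 18 (not isolated)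
Conditions: Me3SiCH2Li, pentane/THF, 0 °C → rt; then MeOH, rt
Reagents that add atoms: (trimethylsilyl)methyllithium, [Li]C[Si](C)(C)C
Why: acyl substitution of a methyl ester by a silyl-stabilised carbanion stops at the ketone level because the β-ketosilane is deprotonated at once to enolate 18, which methanol protonates and C-desilylates to the methyl ketone (C2, C3).

Step 10
Reactants: 19 (5Z,8S)-8-{[tert-butyl(dimethyl)silyl]oxy}-3-methoxy-3,6-dimethyl-9-[2-(propan-2-yl)-1,3-dithian-2-yl]non-5-en-2-one
Product: 20 (5Z,8S)-8-{[tert-butyl(dimethyl)silyl]oxy}-3-methoxy-3,6,11-trimethyldodec-5-ene-2,10-dione (both C3 epimers)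
Conditions: MeI, CaCO3, MeCN/H2O (9:1), 45 °C
Reagents that add atoms: water, O
Why: S-alkylative hydrolysis of a 1,3-dithiane under buffered neutral conditions that leave the silyl ether, the tertiary methyl ether and the olefin alone.

Step 11
Reactants: 20 (5Z,8S)-8-{[tert-butyl(dimethyl)silyl]oxy}-3-methoxy-3,6,11-trimethyldodec-5-ene-2,10-dione
Product: 22 (5Z,8S,9Z)-8-{[tert-butyl(dimethyl)silyl]oxy}-3-methoxy-3,6,11-trimethyl-2,10-bis[(triethylsilyl)oxy]dodeca-1,5,9-triene (both C3 epimers), via dilithium bis-enolate 21 (not isolated)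
Conditions: LiHMDS, THF, −78 °C; then TESCl, Et3N, −78 → −20 °C
Reagents that add atoms: chlorotriethylsilane, CC[Si](Cl)(CC)CC
Why: kinetic double enolisation and O-silylation, in which the methyl ketone can enolise only toward C3, the isopropyl ketone is deprotonated at the CH2 (C5) and not at the hindered methine, and LiHMDS in THF gives the Z(O) enolate of a ketone with a branched acyl group, so C6 ends cis to OSiEt3.

Step 12
Reactants: 22 (5Z,8S,9Z)-8-{[tert-butyl(dimethyl)silyl]oxy}-3-methoxy-3,6,11-trimethyl-2,10-bis[(triethylsilyl)oxy]dodeca-1,5,9-triene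
Product: 25 (3R,3aS,4S,8aR)-4-{[tert-butyl(dimethyl)silyl]oxy}-6,8a-dimethyl-3-(propan-2-yl)-3-[(triethylsilyl)oxy]-3,3a,4,5,8,8a-hexahydroazulen-1(2H)-one, via siloxyallyl cation 23 (not isolated), via cycloheptenyl oxocarbenium ion 24 (not isolated)
Conditions: TESOTf (0.2 equiv), 2,6-di-tert-butyl-4-methylpyridine (0.3 equiv), CH2Cl2 (0.005 M), −78 → −40 °C
Reagents that add atoms: none
Why: Proposed new method: the silyl triflate silylates the tertiary methoxy oxygen of 22 and ionises it (as Et3SiOMe) to the 2-(triethylsiloxy)allyl cation 23, whose tertiary terminus C1 is attacked by C5 of the tethered (Z)-silyl enol ether to give the silyloxocarbenium ion 24; the terminal carbon C3 of the silyl enol ether left on the C1 side then adds to C4 (intramolecular Mukaiyama-type closure) and the carbonyl-bound Et3Si+ returns to triflate, so the process is a stepwise cationic (3+2) cycloaddition, catalytic in TESOTf. The closest known reaction type is the Lewis-acid-promoted intermolecular (3+2) cyclopentanone annulation of 2-siloxyallyl cations with silyl enol ethers or vinyl sulfides, supported by intramolecular (4+3) cycloadditions of tethered oxyallyl cations and by silyl-triflate ionisation of acetals in the presence of silyl enol ethers; a tethered (3+2) version that closes a carbocycle across the first new bond is not established. The cycloheptene closes by 7-(enolexo)-exo-trig attack of C5 on C1, made possible by the Z C8=C9 bond in the tether, and the cyclopentanone by 5-(enolendo)-exo-trig attack of C3 on C4, the same formally unfavourable but documented closure as in the intermolecular annulation. C5 is set by allylic 1,3-strain (with OSiEt3 cis to C6 the C6–H lies in the enol ether plane and the cation, delivered through C7, adds anti to the C6–OTBS group, H5/H6 trans); C1 is set in a chair-like cycloheptene transition state in which the enol ether, the OTBS group and the bulky siloxyallyl unit are pseudo-equatorial and only the methyl is axial (trans ring fusion); C4 is set because C3 is held over the face of the Z enol ether already bonded to C1, and isopropyl trans to C6 is also the preferred outcome if 24 rotates before it closes. The step needs C5–C1 and not C5–C3 bonding (a seven- against a nine-membered ring), capture of 23 faster than E1 loss of a C10 proton (electron-rich enol ether, −78 °C, high dilution) and survival of the enol ethers (the hindered pyridine scavenges TfOH).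

Step 13
Reactants: 25 (3R,3aS,4S,8aR)-4-{[tert-butyl(dimethyl)silyl]oxy}-6,8a-dimethyl-3-(propan-2-yl)-3-[(triethylsilyl)oxy]-3,3a,4,5,8,8a-hexahydroazulen-1(2H)-one
Product: 26 (3R,3aS,4S,8aR)-3,4-dihydroxy-6,8a-dimethyl-3-(propan-2-yl)-3,3a,4,5,8,8a-hexahydroazulen-1(2H)-one
Conditions: HF·pyridine, pyridine, THF, 0 °C → rt
Reagents that add atoms: none
Why: fluoride cleavage of both silyl ethers (Si–F bond formation) under buffered, weakly acidic conditions, so that the tertiary aldol is never exposed to base (retro-aldol, dehydration).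

Step 14
Reactants: 26 (3R,3aS,4S,8aR)-3,4-dihydroxy-6,8a-dimethyl-3-(propan-2-yl)-3,3a,4,5,8,8a-hexahydroazulen-1(2H)-one; 27 4-acetoxybenzoic acid
Product: 28 (3R,3aS,4S,8aR)-3-hydroxy-6,8a-dimethyl-1-oxo-3-(propan-2-yl)-1,2,3,3a,4,5,8,8a-octahydroazulen-4-yl 4-(acetyloxy)benzoate
Conditions: 27, EDC·HCl, DMAP, CH2Cl2, 0 °C → rt
Reagents that add atoms: none
Why: Steglich esterification, in which only the secondary C6–OH reacts because the C4–OH is tertiary and inert to the acyl-pyridinium species.

Step 15
Reactants: 28 (3R,3aS,4S,8aR)-3-hydroxy-6,8a-dimethyl-1-oxo-3-(propan-2-yl)-1,2,3,3a,4,5,8,8a-octahydroazulen-4-yl 4-(acetyloxy)benzoate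
Product: 29 (1S,3R,3aS,4S,8aR)-1,3-dihydroxy-6,8a-dimethyl-3-(propan-2-yl)-1,2,3,3a,4,5,8,8a-octahydroazulen-4-yl 4-(acetyloxy)benzoate
Conditions: Me4NBH(OAc)3, MeCN/AcOH (1:1), −30 → 0 °C
Reagents that add atoms: none
Why: Evans–Saksena hydroxyl-directed reduction, in which the β-oriented C4–OH exchanges onto boron and hydride is delivered internally to the β-face of the C2 carbonyl, giving the 2α-alcohol trans to the directing hydroxyl (anti 1,3-diol) despite the flanking angular methyl; both esters are inert to the acetoxyborohydride.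

Step 16
Reactants: 29 (1S,3R,3aS,4S,8aR)-1,3-dihydroxy-6,8a-dimethyl-3-(propan-2-yl)-1,2,3,3a,4,5,8,8a-octahydroazulen-4-yl 4-(acetyloxy)benzoate
Product: 30 (1S,3R,3aS,4S,8aR)-1,3-dihydroxy-6,8a-dimethyl-3-(propan-2-yl)-1,2,3,3a,4,5,8,8a-octahydroazulen-4-yl 4-hydroxybenzoate
Conditions: pyrrolidine, CH2Cl2, 0 °C → rt
Reagents that add atoms: none
Why: chemoselective aminolysis of the activated phenyl acetate, which leaves the hindered secondary aroyl ester and both free alcohols untouched.

**Compound list**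

1 | 2-methylpropanal (isobutyraldehyde) | CC(C)C=O | starting material
2 | propane-1,3-dithiol | SCCCS | starting material
3 | 2-(propan-2-yl)-1,3-dithiane | CC(C)C1SCCCS1 | intermediate
4 | (R)-epichlorohydrin [(2R)-2-(chloromethyl)oxirane] | ClC[C@H]1CO1 | starting material
5 | 2-lithio-2-(propan-2-yl)-1,3-dithiane | [Li]C1(C(C)C)SCCCS1 | intermediate
6 | lithium (2R)-1-chloro-3-[2-(propan-2-yl)-1,3-dithian-2-yl]propan-2-olate | CC(C)C1(C[C@H](CCl)O[Li])SCCCS1 | intermediate
7 | 2-{[(2R)-oxiran-2-yl]methyl}-2-(propan-2-yl)-1,3-dithiane | CC(C)C1(C[C@@H]2CO2)SCCCS1 | intermediate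
8 | ethyl propiolate | C#CC(=O)OCC | starting material
9 | lithium acetylide of ethyl propiolate | [Li]C#CC(=O)OCC | intermediate
10 | ethyl (5S)-5-hydroxy-6-[2-(propan-2-yl)-1,3-dithian-2-yl]hex-2-ynoate | CCOC(=O)C#CC[C@H](O)CC1(C(C)C)SCCCS1 | intermediate
11 | ethyl (5S)-5-{[tert-butyl(dimethyl)silyl]oxy}-6-[2-(propan-2-yl)-1,3-dithian-2-yl]hex-2-ynoate | CCOC(=O)C#CC[C@H](O[Si](C)(C)C(C)(C)C)CC1(C(C)C)SCCCS1 | intermediate
12 | ethyl (2Z,5S)-5-{[tert-butyl(dimethyl)silyl]oxy}-3-methyl-6-[2-(propan-2-yl)-1,3-dithian-2-yl]hex-2-enoate | CCOC(=O)/C=C(/C)C[C@H](O[Si](C)(C)C(C)(C)C)CC1(C(C)C)SCCCS1 | intermediate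
13 | (2Z,5S)-5-{[tert-butyl(dimethyl)silyl]oxy}-3-methyl-6-[2-(propan-2-yl)-1,3-dithian-2-yl]hex-2-en-1-ol | OC/C=C(/C)C[C@H](O[Si](C)(C)C(C)(C)C)CC1(C(C)C)SCCCS1 | intermediate
14 | 2-[(2S,4Z)-6-bromo-2-{[tert-butyl(dimethyl)silyl]oxy}-4-methylhex-4-en-1-yl]-2-(propan-2-yl)-1,3-dithiane | BrC/C=C(/C)C[C@H](O[Si](C)(C)C(C)(C)C)CC1(C(C)C)SCCCS1 | intermediate
15 | methyl 2-methoxypropanoate (racemic) | COC(C)C(=O)OC | starting material
16 | lithium enolate of methyl 2-methoxypropanoate | COC(O[Li])=C(C)OC | intermediate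
17 | methyl (4Z,7S)-7-{[tert-butyl(dimethyl)silyl]oxy}-2-methoxy-2,5-dimethyl-8-[2-(propan-2-yl)-1,3-dithian-2-yl]oct-4-enoate (both C2 epimers) | COC(=O)C(C)(OC)C/C=C(/C)C[C@H](O[Si](C)(C)C(C)(C)C)CC1(C(C)C)SCCCS1 | intermediate
18 | lithium enolate of the 1-(trimethylsilyl) derivative of ketone 19 (enolate O on C2, Me3Si on C1) | [Li]OC(=C[Si](C)(C)C)C(C)(OC)C/C=C(/C)C[C@H](O[Si](C)(C)C(C)(C)C)CC1(C(C)C)SCCCS1 | intermediate
19 | (5Z,8S)-8-{[tert-butyl(dimethyl)silyl]oxy}-3-methoxy-3,6-dimethyl-9-[2-(propan-2-yl)-1,3-dithian-2-yl]non-5-en-2-one (both C3 epimers) | CC(=O)C(C)(OC)C/C=C(/C)C[C@H](O[Si](C)(C)C(C)(C)C)CC1(C(C)C)SCCCS1 | intermediate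
20 | (5Z,8S)-8-{[tert-butyl(dimethyl)silyl]oxy}-3-methoxy-3,6,11-trimethyldodec-5-ene-2,10-dione (both C3 epimers) | CC(=O)C(C)(OC)C/C=C(/C)C[C@H](O[Si](C)(C)C(C)(C)C)CC(=O)C(C)C | intermediate
21 | dilithium bis(enolate) of 20 (enolised at the terminal methyl and, with Z geometry, at the CH2 next to the isopropyl ketone) | C=C(O[Li])C(C)(OC)C/C=C(/C)C[C@H](O[Si](C)(C)C(C)(C)C)/C=C(\O[Li])C(C)C | intermediate
22 | (5Z,8S,9Z)-8-{[tert-butyl(dimethyl)silyl]oxy}-3-methoxy-3,6,11-trimethyl-2,10-bis[(triethylsilyl)oxy]dodeca-1,5,9-triene (both C3 epimers) | C=C(O[Si](CC)(CC)CC)C(C)(OC)C/C=C(/C)C[C@H](O[Si](C)(C)C(C)(C)C)/C=C(\O[Si](CC)(CC)CC)C(C)C | intermediate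
23 | 2-(triethylsiloxy)allyl cation formed from 22 by loss of methoxide (charge drawn on the tertiary carbon) | C=C(O[Si](CC)(CC)CC)[C+](C)C/C=C(/C)C[C@H](O[Si](C)(C)C(C)(C)C)/C=C(\O[Si](CC)(CC)CC)C(C)C | intermediate
24 | cycloheptenyl silyloxocarbenium ion: cyclohept-3-ene with 1-methyl and 1-[1-(triethylsiloxy)vinyl], 6-OTBS, and at C7 the O-triethylsilylated isobutyryl group (vinyl and acyl side chains trans, acyl and OTBS trans) | C=C(O[Si](CC)(CC)CC)[C@]1(C)CC=C(C)C[C@H](O[Si](C)(C)C(C)(C)C)[C@H]1C(=[O+][Si](CC)(CC)CC)C(C)C | intermediate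
25 | (3R,3aS,4S,8aR)-4-{[tert-butyl(dimethyl)silyl]oxy}-6,8a-dimethyl-3-(propan-2-yl)-3-[(triethylsilyl)oxy]-3,3a,4,5,8,8a-hexahydroazulen-1(2H)-one | CC1=CC[C@]2(C)[C@@H]([C@@H](O[Si](C)(C)C(C)(C)C)C1)[C@](O[Si](CC)(CC)CC)(C(C)C)CC2=O | intermediate
26 | (3R,3aS,4S,8aR)-3,4-dihydroxy-6,8a-dimethyl-3-(propan-2-yl)-3,3a,4,5,8,8a-hexahydroazulen-1(2H)-one | CC1=CC[C@]2(C)[C@@H]([C@@H](O)C1)[C@](O)(C(C)C)CC2=O | intermediate
27 | 4-acetoxybenzoic acid | CC(=O)Oc1ccc(cc1)C(=O)O | starting material
28 | (3R,3aS,4S,8aR)-3-hydroxy-6,8a-dimethyl-1-oxo-3-(propan-2-yl)-1,2,3,3a,4,5,8,8a-octahydroazulen-4-yl 4-(acetyloxy)benzoate | CC1=CC[C@]2(C)[C@@H]([C@@H](OC(=O)c3ccc(OC(C)=O)cc3)C1)[C@](O)(C(C)C)CC2=O | intermediate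
29 | (1S,3R,3aS,4S,8aR)-1,3-dihydroxy-6,8a-dimethyl-3-(propan-2-yl)-1,2,3,3a,4,5,8,8a-octahydroazulen-4-yl 4-(acetyloxy)benzoate | CC1=CC[C@]2(C)[C@@H]([C@@H](OC(=O)c3ccc(OC(C)=O)cc3)C1)[C@](O)(C(C)C)C[C@@H]2O | intermediate
30 | (1S,3R,3aS,4S,8aR)-1,3-dihydroxy-6,8a-dimethyl-3-(propan-2-yl)-1,2,3,3a,4,5,8,8a-octahydroazulen-4-yl 4-hydroxybenzoate | CC1=CC[C@]2(C)[C@@H]([C@@H](OC(=O)c3ccc(O)cc3)C1)[C@](O)(C(C)C)C[C@@H]2O | target

**Step count and risks**

Total steps: 16. Longest linear sequence: 16 (steps 1–16; the partners 4, 8, 15 and 27 are purchased).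

Steps most likely to fail:

1. Step 12 (proposed new method). What may go wrong: after ionisation the cation loses a proton from C10, or the first C–C bond forms but the silyloxocarbenium ion is desilylated before the second bond closes, or the two faces of the planar C1 terminus are not well distinguished. Fallback with known chemistry, from 22, returning at 26: the two bonds are made in two separate, established operations. 22 is treated with stoichiometric TiCl4 in CH2Cl2 at −78 °C and worked up with water. This Lewis-acid tertiary alkylation of a silyl enol ether, run so that both silyl groups are stripped, should stop at the monocyclic 1,4-diketone F1. Kinetic deprotonation of the acetyl methyl group of F1 (LDA, THF, −78 °C) and intramolecular aldol addition to the isopropyl ketone should give the β-hydroxy ketone F2 (the 6-O-TBS ether of 26). The reversible aldol should settle C4 with isopropyl trans to C6. HF·pyridine then returns the material to the route at 26.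

2. Step 11. What may go wrong: loss of enolate geometry, β-elimination of the C6 silyloxy group or incomplete trapping, because two different ketones must be enolised and silylated under one set of conditions. Fallback, from 19, returning at 25: the two enol ethers are made one at a time, with the dithiane protecting the second ketone during the first enolisation. 19, which has only the methyl ketone, is enolised and silylated (LiHMDS, TBSCl) to the TBS enol ether F3. The dithiane is removed as in step 10 to give the ketone F4. The single remaining ketone is then enolised under conditions chosen for Z geometry alone (LiHMDS, THF/DMPU, TESCl) to the mixed bis(enol ether) F5. Under the conditions of step 12, F5 should give 25 directly, because the silyl group on the C2 oxygen is expelled in that step whichever it is.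

3. Step 15. What may go wrong: slow exchange of the hindered tertiary hydroxyl onto boron, so that undirected hydride attack on the α-face (anti to the angular methyl) competes and the C2 epimer forms. Fallback, from 28, returning at 29, with no new compound: reagent control in place of substrate direction. A Corey–Bakshi–Shibata reduction with the (R)-2-methyl-oxazaborolidine catalyst and catecholborane distinguishes the quaternary C1 from the CH2 at C3 and should deliver hydride to the β-face whatever the hydroxyl does.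

**Further compounds**

F1 | step 12 | monocyclic 1,4-diketone: 1-acetyl-1,4-dimethylcyclohept-3-ene with 6-{[tert-butyl(dimethyl)silyl]oxy} and 7-(2-methylpropanoyl) (acetyl and 2-methylpropanoyl trans, 2-methylpropanoyl and silyloxy trans) | CC(=O)[C@]1(C)CC=C(C)C[C@H](O[Si](C)(C)C(C)(C)C)[C@H]1C(=O)C(C)C
F2 | step 12 | (3R,3aS,4S,8aR)-4-{[tert-butyl(dimethyl)silyl]oxy}-3-hydroxy-6,8a-dimethyl-3-(propan-2-yl)-3,3a,4,5,8,8a-hexahydroazulen-1(2H)-one | CC1=CC[C@]2(C)[C@@H]([C@@H](O[Si](C)(C)C(C)(C)C)C1)[C@](O)(C(C)C)CC2=O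
F3 | step 11 | TBS enol ether of 19: 2-[(2S,4Z)-2,8-bis{[tert-butyl(dimethyl)silyl]oxy}-7-methoxy-4,7-dimethylnona-4,8-dien-1-yl]-2-(propan-2-yl)-1,3-dithiane | C=C(O[Si](C)(C)C(C)(C)C)C(C)(OC)C/C=C(/C)C[C@H](O[Si](C)(C)C(C)(C)C)CC1(C(C)C)SCCCS1
F4 | step 11 | (5S,7Z)-5,11-bis{[tert-butyl(dimethyl)silyl]oxy}-10-methoxy-2,7,10-trimethyldodeca-7,11-dien-3-one | C=C(O[Si](C)(C)C(C)(C)C)C(C)(OC)C/C=C(/C)C[C@H](O[Si](C)(C)C(C)(C)C)CC(=O)C(C)C
F5 | step 11 | (5Z,8S,9Z)-2,8-bis{[tert-butyl(dimethyl)silyl]oxy}-3-methoxy-3,6,11-trimethyl-10-[(triethylsilyl)oxy]dodeca-1,5,9-triene | C=C(O[Si](C)(C)C(C)(C)C)C(C)(OC)C/C=C(/C)C[C@H](O[Si](C)(C)C(C)(C)C)/C=C(\O[Si](CC)(CC)CC)C(C)C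
F0 | step 15 | none | none
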